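## Retrosynthetic overview

1. The target comes from its bis-silyl ether 34 by fluoride deprotection. No ring is formed at any stage; the phenyl ring arrives intact in benzaldehyde.
2. The C9–C10 diene bond is made late by a Negishi sp2–sp2 coupling of fragment A (C1–C9 vinyl iodide 17) with fragment B (C10–C14 plus phenyl, alkenylzinc from vinyl iodide 31).
3. Fragment A: C3 by CBS reduction of an enone, C4=C5 by Wittig olefination, C6/C7 by an Evans syn aldol onto (E)-3-iodo-2-methylpropenal, itself from propargyl alcohol by carboalumination–iodination.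
4. Fragment B: C12 from the (S)-Roche ester, the C10=C11 iodoalkene by Corey–Fuchs, methylation and hydrozirconation–iodination, the C13=C14 styrene by Julia–Kocienski olefination with benzaldehyde.

Assumption: (4R)-4-benzyl-1,3-oxazolidin-2-one (chiral auxiliary, recovered in step 5) and 1-phenyl-1H-tetrazole-5-thiol are used as bought reagents, 2-bromopentan-3-one is bought as the racemate, TBS means tert-butyldimethylsilyl, cyclopentadienyl ligands are drawn σ-bonded in SMILES, and 34 and 35 are named with the carbon numbering of the target.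

The target is (3R,4E,6S,7R,8E,10E,12S,13E)-4,6,8,10,12-pentamethyl-14-phenyltetradeca-4,8,10,13-tetraene-3,7-diol; C6-methyl and C7-hydroxyl are syn.

## Fragment A (C1–C9)

Step 1
Reactants: 1 prop-2-yn-1-ol
Product: 3 (E)-3-iodo-2-methylprop-2-en-1-ol, via alkenylalane 2 (not isolated)
Conditions: AlMe3 (3 equiv), Cp2ZrCl2 (0.25 equiv), CH2Cl2, 0 °C → rt, 18 h; then I2, THF, –30 → 0 °C
Reagents that add atoms: trimethylaluminium C[Al](C)C; iodine II
Why: Negishi zirconium-catalysed carboalumination adds methyl and aluminium syn across the alkyne with aluminium at the terminus, and iodinolysis with retention gives only the (E)-iodide.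

Step 2
Reactants: 3 (E)-3-iodo-2-methylprop-2-en-1-ol
Product: 4 (E)-3-iodo-2-methylprop-2-enal
Conditions: MnO2 (15 equiv), CH2Cl2, rt, 2 h; filtered solution used directly
Reagents that add atoms: none
Why: Heterogeneous allylic oxidation with MnO2 stops at the enal and leaves the vinyl iodide and the alkene geometry untouched.

Step 3
Reactants: 5 propanoyl chloride
Product: 6 (4R)-4-benzyl-3-propanoyl-1,3-oxazolidin-2-one
Conditions: (4R)-4-benzyl-1,3-oxazolidin-2-one, n-BuLi, THF, –78 °C; then 5, –78 → 0 °C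
Reagents that add atoms: (4R)-4-benzyl-1,3-oxazolidin-2-one O=C1N[C@H](Cc2ccccc2)CO1
Why: N-acylation of the lithiated oxazolidinone by the acid chloride gives the propionimide needed for an auxiliary-controlled aldol reaction.

Step 4
Reactants: 6 (4R)-4-benzyl-3-propanoyl-1,3-oxazolidin-2-one; 4 (E)-3-iodo-2-methylprop-2-enal
Product: 8 (4R)-4-benzyl-3-[(2R,3R,4E)-3-hydroxy-5-iodo-2,4-dimethylpent-4-enoyl]-1,3-oxazolidin-2-one, via boron enolate 7 (not isolated)
Conditions: Bu2BOTf, i-Pr2NEt, CH2Cl2, –78 → 0 °C; then 4, –78 → 0 °C; pH 7 buffer, MeOH, 30% H2O2, 0 °C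
Reagents that add atoms: none
Why: Evans syn aldol reaction, in which the (Z)-boron enolate reacts through a chair Zimmerman–Traxler transition state on the face away from the benzyl group and so sets (2R,3R), the C6 and C7 centres of the target, with high diastereoselectivity.

Step 5
Reactants: 8 aldol adduct
Product: 9 (2R,3R,4E)-3-hydroxy-5-iodo-N-methoxy-N,2,4-trimethylpent-4-enamide
Conditions: MeNH(OMe)·HCl, AlMe3, THF, –20 → 0 °C
Reagents that add atoms: N,O-dimethylhydroxylamine hydrochloride CNOC.Cl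
Why: Weinreb transamidation with the aluminium amide, helped by the free β-hydroxyl, releases the auxiliary without touching either stereocentre.

Step 6
Reactants: 9 Weinreb amide
Product: 10 (2R,3R,4E)-3-(TBSO)-5-iodo-N-methoxy-N,2,4-trimethylpent-4-enamide
Conditions: TBSOTf, 2,6-lutidine, CH2Cl2, –78 → 0 °C
Reagents that add atoms: tert-butyldimethylsilyl triflate CC(C)(C)[Si](C)(C)OS(=O)(=O)C(F)(F)F
Why: Silyl triflate silylation protects the hindered secondary allylic alcohol so that the aldehyde made next cannot undergo retro-aldol cleavage.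

Step 7
Reactants: 10 silylated Weinreb amide
Product: 11 (2R,3R,4E)-3-(TBSO)-5-iodo-2,4-dimethylpent-4-enal
Conditions: i-Bu2AlH, THF, –78 °C; aq. potassium sodium tartrate work-up
Reagents that add atoms: none
Why: The Weinreb amide is reduced to a chelated tetrahedral intermediate that collapses to the aldehyde only on work-up, so there is no over-reduction and no epimerisation.

Step 8
Reactants: 12 2-bromopentan-3-one
Product: 14 2-(triphenylphosphoranylidene)pentan-3-one, via phosphonium bromide 13 (not isolated)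
Conditions: PPh3, toluene, 90 °C; then 2 M aq. NaOH, CH2Cl2, rt
Reagents that add atoms: triphenylphosphine c1ccc(cc1)P(c1ccccc1)c1ccccc1
Why: SN2 quaternisation of PPh3 by the α-bromoketone followed by deprotonation of the acidic salt gives the stabilised keto ylide.

Step 9
Reactants: 11 aldehyde; 14 keto ylide
Product: 15 (4E,6S,7R,8E)-7-(TBSO)-9-iodo-4,6,8-trimethylnona-4,8-dien-3-one
Conditions: toluene, 100 °C, 36 h
Reagents that add atoms: none
Why: Wittig olefination with a stabilised α-branched ylide gives the (E)-trisubstituted enone selectively.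

Step 10
Reactants: 15 enone
Product: 16 (3R,4E,6S,7R,8E)-7-(TBSO)-9-iodo-4,6,8-trimethylnona-4,8-dien-3-ol
Conditions: (S)-Me-CBS oxazaborolidine [(3aS)-1-methyl-3,3-diphenylhexahydropyrrolo[1,2-c][1,3,2]oxazaborole] (0.5 equiv), catecholborane (2 equiv), toluene, –78 → –40 °C; then MeOH
Reagents that add atoms: none
Why: Corey–Bakshi–Shibata reduction, in which the (S)-oxazaborolidine binds the ketone with the larger alkenyl group away from the catalyst and delivers hydride to one face, setting (3R) independently of the distant C6/C7 centres.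

Step 11
Reactants: 16 allylic alcohol
Product: 17 (1E,3R,4S,5E,7R)-3,7-bis(TBSO)-1-iodo-2,4,6-trimethylnona-1,5-diene
Conditions: TBSOTf, 2,6-lutidine, CH2Cl2, –78 °C
Reagents that add atoms: tert-butyldimethylsilyl triflate CC(C)(C)[Si](C)(C)OS(=O)(=O)C(F)(F)F
Why: Silylation masks the acidic hydroxyl so that the alkenylzinc reagent of the coupling is not quenched, and both silyl ethers can later be removed together.

## Fragment B (C10–C14 and phenyl)

Step 12
Reactants: 18 methyl (2S)-3-hydroxy-2-methylpropanoate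
Product: 19 methyl (2S)-3-(TBSO)-2-methylpropanoate
Conditions: TBSCl, imidazole, CH2Cl2, rt
Reagents that add atoms: tert-butyldimethylsilyl chloride CC(C)(C)[Si](C)(C)Cl
Why: Standard silylation of the primary alcohol of the Roche ester, which supplies the C12 stereocentre from the chiral pool.

Step 13
Reactants: 19 silylated Roche ester
Product: 20 (2S)-3-(TBSO)-2-methylpropanal
Conditions: i-Bu2AlH (1.05 equiv), CH2Cl2, –78 °C
Reagents that add atoms: none
Why: Low-temperature hydride reduction stops at the aldehyde through the aluminium hemiacetal, and the α-stereocentre is not enolised under these conditions.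

Step 14
Reactants: 20 aldehyde
Product: 21 tert-butyl{[(2R)-4,4-dibromo-2-methylbut-3-en-1-yl]oxy}dimethylsilane
Conditions: CBr4, PPh3, Zn dust, CH2Cl2, rt (ylide pre-formed); then 20, 0 °C
Reagents that add atoms: carbon tetrabromide BrC(Br)(Br)Br
Why: Corey–Fuchs dibromo-olefination is a Wittig reaction of Ph3P=CBr2 under non-basic conditions, so the α-stereocentre is retained (the descriptor changes to R only through priorities).

Step 15
Reactants: 21 dibromo-olefin
Product: 23 tert-butyldimethyl{[(2R)-2-methylpent-3-yn-1-yl]oxy}silane, via lithium acetylide 22 (not isolated)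
Conditions: n-BuLi (2.2 equiv), THF, –78 °C; then MeI, –78 °C → rt
Reagents that add atoms: iodomethane CI
Why: Second stage of the Corey–Fuchs reaction, in which Br/Li exchange and Fritsch–Buttenberg–Wiechell rearrangement give the lithium acetylide that is C-methylated by MeI.

Step 16
Reactants: 23 methyl alkyne
Product: 25 tert-butyl{[(2R,3E)-4-iodo-2-methylpent-3-en-1-yl]oxy}dimethylsilane, via alkenylzirconocene 24 (not isolated)
Conditions: Cp2Zr(H)Cl (2.5 equiv), THF, 50 °C, 1 h; then I2, THF, 0 °C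
Reagents that add atoms: iodine II
Why: Hydrozirconation is a syn addition that, with excess Cp2Zr(H)Cl, equilibrates zirconium to the less hindered methyl-bearing carbon, and iodinolysis with retention gives the (E)-2-iodoalkene with iodine trans to the stereocentre-bearing carbon.

Step 17
Reactants: 25 silyl ether
Product: 26 (2R,3E)-4-iodo-2-methylpent-3-en-1-ol
Conditions: Bu4NF, THF, 0 °C → rt
Reagents that add atoms: none
Why: Fluoride cleaves the primary silyl ether through the strong Si–F bond without affecting the vinyl iodide.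

Step 18
Reactants: 26 alcohol
Product: 27 5-{[(2R,3E)-4-iodo-2-methylpent-3-en-1-yl]sulfanyl}-1-phenyl-1H-tetrazole
Conditions: 1-phenyl-1H-tetrazole-5-thiol, PPh3, DIAD, THF, 0 °C → rt
Reagents that add atoms: 1-phenyl-1H-tetrazole-5-thiol Sc1nnnn1-c1ccccc1
Why: Mitsunobu thioetherification displaces the activated primary oxyphosphonium by SN2 at CH2, so the neighbouring stereocentre is not involved.

Step 19
Reactants: 27 sulfide
Product: 28 5-{[(2R,3E)-4-iodo-2-methylpent-3-en-1-yl]sulfonyl}-1-phenyl-1H-tetrazole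
Conditions: (NH4)6Mo7O24·4H2O (0.1 equiv), 30% aq. H2O2, EtOH, 0 °C → rt
Reagents that add atoms: hydrogen peroxide OO
Why: Molybdate-catalysed peroxide oxidation takes the sulfide to the sulfone chemoselectively, the iodo-substituted alkene being too electron-poor to be epoxidised.

Step 20
Reactants: 28 tetrazolyl sulfone; 29 benzaldehyde
Product: 31 [(1E,3S,4E)-5-iodo-3-methylhexa-1,4-dien-1-yl]benzene, via sulfonyl carbanion 30 (not isolated)
Conditions: KN(SiMe3)2, DME, –60 °C, 30 min; then 29, –60 °C → rt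
Reagents that add atoms: none
Why: Julia–Kocienski olefination, in which addition of the metalated sulfone to benzaldehyde, Smiles rearrangement and loss of SO2 and tetrazololate give the conjugated (E)-styrene without any carbonyl group next to the C12 centre.

## Coupling and end game

Step 21
Reactants: 31 fragment B vinyl iodide; 17 fragment A vinyl iodide
Product: 34 (3R,4E,6S,7R,8E,10E,12S,13E)-3,7-bis(TBSO)-4,6,8,10,12-pentamethyl-14-phenyltetradeca-4,8,10,13-tetraene, via alkenyllithium 32 (not isolated), via alkenylzinc chloride 33 (not isolated)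
Conditions: 31 (1.3 equiv), t-BuLi (2.6 equiv), Et2O, –78 °C; ZnCl2 (THF), –78 → 0 °C; then 17, Pd(PPh3)4 (5 mol %), THF, rt
Reagents that add atoms: none
Why: Negishi cross-coupling, in which I/Li exchange and transmetalation to zinc keep the alkene geometry and the zerovalent-palladium-catalysed sp2–sp2 coupling is stereospecific, giving the (8E,10E)-diene without touching any stereocentre.

Step 22
Reactants: 34 bis-silyl ether
Product: 35 (3R,4E,6S,7R,8E,10E,12S,13E)-4,6,8,10,12-pentamethyl-14-phenyltetradeca-4,8,10,13-tetraene-3,7-diol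
Conditions: Bu4NF (6 equiv), THF, rt → 40 °C
Reagents that add atoms: none
Why: Fluoride desilylation under non-acidic conditions frees both alcohols without ionising the dienylic C7 carbinol or isomerising the skipped diene.

## Compound list

1 | prop-2-yn-1-ol | C#CCO | starting material
2 | (E)-[3-(dimethylalumanyloxy)-2-methylprop-1-en-1-yl]dimethylalane | C[Al](C)OC/C(C)=C/[Al](C)C | intermediate
3 | (E)-3-iodo-2-methylprop-2-en-1-ol | OC/C(C)=C/I | intermediate
4 | (E)-3-iodo-2-methylprop-2-enal | O=C/C(C)=C/I | intermediate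
5 | propanoyl chloride | CCC(Cl)=O | starting material
6 | (4R)-4-benzyl-3-propanoyl-1,3-oxazolidin-2-one | CCC(=O)N1[C@H](Cc2ccccc2)COC1=O | intermediate
7 | dibutylboron (Z)-enolate of 6 | C/C=C(\OB(CCCC)CCCC)N1[C@H](Cc2ccccc2)COC1=O | intermediate
8 | (4R)-4-benzyl-3-[(2R,3R,4E)-3-hydroxy-5-iodo-2,4-dimethylpent-4-enoyl]-1,3-oxazolidin-2-one | O=C([C@H](C)[C@@H](O)/C(C)=C/I)N1[C@H](Cc2ccccc2)COC1=O | intermediate
9 | (2R,3R,4E)-3-hydroxy-5-iodo-N-methoxy-N,2,4-trimethylpent-4-enamide | CON(C)C(=O)[C@H](C)[C@@H](O)/C(C)=C/I | intermediate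
10 | (2R,3R,4E)-3-(TBSO)-5-iodo-N-methoxy-N,2,4-trimethylpent-4-enamide | CON(C)C(=O)[C@H](C)[C@@H](O[Si](C)(C)C(C)(C)C)/C(C)=C/I | intermediate
11 | (2R,3R,4E)-3-(TBSO)-5-iodo-2,4-dimethylpent-4-enal | O=C[C@H](C)[C@@H](O[Si](C)(C)C(C)(C)C)/C(C)=C/I | intermediate
12 | 2-bromopentan-3-one (racemic) | CCC(=O)C(C)Br | starting material
13 | (3-oxopentan-2-yl)triphenylphosphonium bromide | CCC(=O)C(C)[P+](c1ccccc1)(c1ccccc1)c1ccccc1.[Br-] | intermediate
14 | 2-(triphenylphosphoranylidene)pentan-3-one | CCC(=O)C(C)=P(c1ccccc1)(c1ccccc1)c1ccccc1 | intermediate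
15 | (4E,6S,7R,8E)-7-(TBSO)-9-iodo-4,6,8-trimethylnona-4,8-dien-3-one | CCC(=O)/C(C)=C/[C@H](C)[C@@H](O[Si](C)(C)C(C)(C)C)/C(C)=C/I | intermediate
16 | (3R,4E,6S,7R,8E)-7-(TBSO)-9-iodo-4,6,8-trimethylnona-4,8-dien-3-ol | CC[C@@H](O)/C(C)=C/[C@H](C)[C@@H](O[Si](C)(C)C(C)(C)C)/C(C)=C/I | intermediate
17 | (1E,3R,4S,5E,7R)-3,7-bis(TBSO)-1-iodo-2,4,6-trimethylnona-1,5-diene | CC[C@@H](O[Si](C)(C)C(C)(C)C)/C(C)=C/[C@H](C)[C@@H](O[Si](C)(C)C(C)(C)C)/C(C)=C/I | intermediate
18 | methyl (2S)-3-hydroxy-2-methylpropanoate | COC(=O)[C@@H](C)CO | starting material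
19 | methyl (2S)-3-(TBSO)-2-methylpropanoate | COC(=O)[C@@H](C)CO[Si](C)(C)C(C)(C)C | intermediate
20 | (2S)-3-(TBSO)-2-methylpropanal | O=C[C@@H](C)CO[Si](C)(C)C(C)(C)C | intermediate
21 | tert-butyl{[(2R)-4,4-dibromo-2-methylbut-3-en-1-yl]oxy}dimethylsilane | BrC(Br)=C[C@@H](C)CO[Si](C)(C)C(C)(C)C | intermediate
22 | lithium (3R)-4-(TBSO)-3-methylbut-1-yn-1-ide | [Li]C#C[C@@H](C)CO[Si](C)(C)C(C)(C)C | intermediate
23 | tert-butyldimethyl{[(2R)-2-methylpent-3-yn-1-yl]oxy}silane | CC#C[C@@H](C)CO[Si](C)(C)C(C)(C)C | intermediate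
24 | chlorobis(cyclopentadienyl)[(2E,4R)-5-(TBSO)-4-methylpent-2-en-2-yl]zirconium | C/C(=C\[C@@H](C)CO[Si](C)(C)C(C)(C)C)[Zr](Cl)(C1C=CC=C1)C1C=CC=C1 | intermediate
25 | tert-butyl{[(2R,3E)-4-iodo-2-methylpent-3-en-1-yl]oxy}dimethylsilane | C/C(I)=C\[C@@H](C)CO[Si](C)(C)C(C)(C)C | intermediate
26 | (2R,3E)-4-iodo-2-methylpent-3-en-1-ol | C/C(I)=C\[C@@H](C)CO | intermediate
27 | 5-{[(2R,3E)-4-iodo-2-methylpent-3-en-1-yl]sulfanyl}-1-phenyl-1H-tetrazole | C/C(I)=C\[C@@H](C)CSc1nnnn1-c1ccccc1 | intermediate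
28 | 5-{[(2R,3E)-4-iodo-2-methylpent-3-en-1-yl]sulfonyl}-1-phenyl-1H-tetrazole | C/C(I)=C\[C@@H](C)CS(=O)(=O)c1nnnn1-c1ccccc1 | intermediate
29 | benzaldehyde | O=Cc1ccccc1 | starting material
30 | potassium salt of the α-sulfonyl carbanion of 28 | C/C(I)=C\[C@@H](C)[CH-]S(=O)(=O)c1nnnn1-c1ccccc1.[K+] | intermediate
31 | [(1E,3S,4E)-5-iodo-3-methylhexa-1,4-dien-1-yl]benzene | C/C(I)=C\[C@@H](C)/C=C/c1ccccc1 | intermediate
32 | [(2Z,4S,5E)-4-methyl-6-phenylhexa-2,5-dien-2-yl]lithium (Li in place of I in 31, geometry retained) | [Li]/C(C)=C/[C@@H](C)/C=C/c1ccccc1 | intermediate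
33 | chloro[(2E,4S,5E)-4-methyl-6-phenylhexa-2,5-dien-2-yl]zinc | Cl[Zn]/C(C)=C/[C@@H](C)/C=C/c1ccccc1 | intermediate
34 | (3R,4E,6S,7R,8E,10E,12S,13E)-3,7-bis(TBSO)-4,6,8,10,12-pentamethyl-14-phenyltetradeca-4,8,10,13-tetraene | CC[C@@H](O[Si](C)(C)C(C)(C)C)/C(C)=C/[C@H](C)[C@@H](O[Si](C)(C)C(C)(C)C)/C(C)=C/C(C)=C/[C@@H](C)/C=C/c1ccccc1 | intermediate
35 | (3R,4E,6S,7R,8E,10E,12S,13E)-4,6,8,10,12-pentamethyl-14-phenyltetradeca-4,8,10,13-tetraene-3,7-diol | CC[C@@H](O)/C(C)=C/[C@H](C)[C@@H](O)/C(C)=C/C(C)=C/[C@@H](C)/C=C/c1ccccc1 | target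

## Step count and risks

Total step count: 22. Longest linear sequence: 11 steps (1, 2, 4, 5, 6, 7, 9, 10, 11, 21, 22; the fragment B line 12–20, 21, 22 is equally long).

The three steps most likely to fail:

Step 21 (Negishi coupling). Both partners are hindered and the diene carries 1,3-related methyl groups; protonation or homocoupling of the alkenylmetal could dominate. The fallback reverses the polarity and avoids any organolithium. It sets out from 17, which is borylated (B2pin2, PdCl2(dppf), KOPh, toluene, 50 °C) to 2-[(1E,3R,4S,5E,7R)-3,7-bis(TBSO)-2,4,6-trimethylnona-1,5-dien-1-yl]-4,4,5,5-tetramethyl-1,3,2-dioxaborolane F1. Suzuki–Miyaura coupling of this boronate with iodide 31 (Pd(PPh3)4, aq. K3PO4, THF, 45 °C) comes back to the route at 34.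

Step 20 (Julia–Kocienski olefination). The E/Z ratio with an aromatic aldehyde may be mediocre, and the metalated sulfone may decompose. The fallback swaps the roles of the partners. It sets out from 26, which is oxidised (Dess–Martin periodinane, NaHCO3, CH2Cl2, 0 °C) to the labile (2R,3E)-4-iodo-2-methylpent-3-enal F2. This is used at once, without chromatography, in a Horner–Wadsworth–Emmons reaction with lithiated diethyl benzylphosphonate (n-BuLi, THF, –78 °C → rt), which is reliably E-selective and comes back at 31.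

Step 9 (Wittig with the keto ylide). The α-branched stabilised ylide reacts slowly with the hindered aldehyde, and long heating risks epimerisation at C6 or loss of the silyloxy group. The fallback sets out from 11 and replaces steps 9 and 10:
- Wittig with the more reactive ethyl 2-(triphenylphosphoranylidene)propanoate (CH2Cl2, 40 °C) gives ethyl (2E,4S,5R,6E)-5-(TBSO)-7-iodo-2,4,6-trimethylhepta-2,6-dienoate F3.
- i-Bu2AlH (CH2Cl2, –78 °C) gives (2E,4S,5R,6E)-5-(TBSO)-7-iodo-2,4,6-trimethylhepta-2,6-dien-1-ol F4.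
- MnO2 (CH2Cl2, rt) gives (2E,4S,5R,6E)-5-(TBSO)-7-iodo-2,4,6-trimethylhepta-2,6-dienal F5.
- Catalytic asymmetric ethylation with Et2Zn and (+)-MIB [(2R)-3-exo-morpholinoisoborneol] (toluene, 0 °C) is expected to give the (3R) carbinol, by analogy with the (2S) ligand giving (S)-1-phenylpropan-1-ol from benzaldehyde, and comes back at 16.

Further compounds

F1 | step 21 | 2-[(1E,3R,4S,5E,7R)-3,7-bis(TBSO)-2,4,6-trimethylnona-1,5-dien-1-yl]-4,4,5,5-tetramethyl-1,3,2-dioxaborolane | CC[C@@H](O[Si](C)(C)C(C)(C)C)/C(C)=C/[C@H](C)[C@@H](O[Si](C)(C)C(C)(C)C)/C(C)=C/B1OC(C)(C)C(C)(C)O1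
F2 | step 20 | (2R,3E)-4-iodo-2-methylpent-3-enal | C/C(I)=C\[C@@H](C)C=O
F3 | step 9 | ethyl (2E,4S,5R,6E)-5-(TBSO)-7-iodo-2,4,6-trimethylhepta-2,6-dienoate | CCOC(=O)/C(C)=C/[C@H](C)[C@@H](O[Si](C)(C)C(C)(C)C)/C(C)=C/I
F4 | step 9 | (2E,4S,5R,6E)-5-(TBSO)-7-iodo-2,4,6-trimethylhepta-2,6-dien-1-ol | OC/C(C)=C/[C@H](C)[C@@H](O[Si](C)(C)C(C)(C)C)/C(C)=C/I
F5 | step 9 | (2E,4S,5R,6E)-5-(TBSO)-7-iodo-2,4,6-trimethylhepta-2,6-dienal | O=C/C(C)=C/[C@H](C)[C@@H](O[Si](C)(C)C(C)(C)C)/C(C)=C/I
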